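## Retrosynthetic overview

1. Target 21 comes from 20 by removal of the aryl tert-butyldimethylsilyl ether and the tertiary triethylsilyl ether with buffered fluoride.
2. The strategy rests on the tetrasubstituted A ring: C1' carries the cinnamoyl group, C2' and C4' carry oxygen, C3' between them carries the side chain, and C5'/C6' are CH. The ring is cut at C1'–C2' and C5'–C6' into diene 11 (C2'–C3'–C4'–C5', with both oxygens and the chain) and terminal enynone 18 (C6'–C1' and the complete cinnamoyl unit).
3. Diene 11 comes from methyl acetoacetate, C-alkylated with iodide 5 and then silylated twice. Iodide 5 comes from (R)-linalool by vinyl hydroboration, iodination and silylation; the carbinol centre is taken from the chiral pool and never reacts.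
4. Enynone 18 comes from p-coumaric acid through its silylated Weinreb amide and ethynylmagnesium bromide.
5. Ring order: only the A ring is built (step 10); the B ring is carried in from p-coumaric acid.

Key step: step 10

Remark: (R)-linalool of high enantiomeric purity is assumed, since its carbinol centre becomes that of the target. The enol and ketene-acetal geometries of 9–11 and the transient sp3 centres of 8 and 19 are uncontrolled and inconsequential, so the SMILES leave them open.

## Route

Step 1
Reactants: 1 (R)-(−)-linalool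
Product: 3 (R)-3,7-dimethyloct-6-ene-1,3-diol, via B-alkyl-9-borabicyclo[3.3.1]nonane adduct 2 (not isolated)
Conditions: 9-BBN (2.2 equiv), THF, 0 °C → rt; then 3 M aq NaOH, 30% H2O2, 0 °C → rt
Reagents that add atoms: hydrogen peroxide, OO
Why: Hydroboration–oxidation: 9-BBN adds in the anti-Markovnikov sense to the monosubstituted vinyl group far faster than to the trisubstituted alkene (the excess allows for B–H consumed by the tertiary hydroxyl), and the carbinol centre, not a reacting atom, keeps its configuration.

Step 2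
Reactants: 3 (R)-3,7-dimethyloct-6-ene-1,3-diol
Product: 4 (R)-1-iodo-3,7-dimethyloct-6-en-3-ol
Conditions: PPh3, I2, imidazole, CH2Cl2, 0 °C → rt
Reagents that add atoms: iodine, II
Why: Appel-type iodination: only the unhindered primary hydroxyl forms an alkoxyphosphonium ion that iodide can displace by SN2, so the tertiary carbinol and its (R) centre are left as they are.

Step 3
Reactants: 4 (R)-1-iodo-3,7-dimethyloct-6-en-3-ol
Product: 5 triethyl{[(3R)-1-iodo-3,7-dimethyloct-6-en-3-yl]oxy}silane
Conditions: TESOTf, 2,6-lutidine, CH2Cl2, −78 → 0 °C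
Reagents that add atoms: triethylsilyl trifluoromethanesulfonate, CC[Si](CC)(CC)OS(=O)(=O)C(F)(F)F
Why: Silylation with a silyl triflate and a hindered pyridine base is the standard way to cap a tertiary alcohol; the ether prevents hemiketal or lactone formation with the β-keto ester to come and survives the enolate, amide-base and thermal steps.

Step 4
Reactants: 5 triethyl{[(3R)-1-iodo-3,7-dimethyloct-6-en-3-yl]oxy}silane; 6 methyl acetoacetate
Product: 8 methyl (5R)-2-acetyl-5,9-dimethyl-5-(triethylsilyloxy)dec-8-enoate, via sodium enolate of methyl acetoacetate 7 (not isolated)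
Conditions: 6 (2.2 equiv), NaH (2.0 equiv), THF–DMF, 0 °C; then 5, 55 °C
Reagents that add atoms: none
Why: Acetoacetic ester C-alkylation: the soft sodium enolate displaces the primary iodide by SN2, excess enolate suppresses dialkylation, and the new C2 centre is formed as an inconsequential epimer mixture.

Step 5
Reactants: 8 methyl (5R)-2-acetyl-5,9-dimethyl-5-(triethylsilyloxy)dec-8-enoate
Product: 9 methyl (5R)-5,9-dimethyl-5-(triethylsilyloxy)-2-[1-(trimethylsilyloxy)ethylidene]dec-8-enoate
Conditions: TMSCl, Et3N, toluene, rt, 48–72 h; filtration under argon, no aqueous work-up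
Reagents that add atoms: chlorotrimethylsilane, C[Si](C)(C)Cl
Why: O-Silylation of the β-keto ester enol under soft-enolisation conditions (amine base, silyl chloride) gives the β-silyloxy enoate, the established first stage of bis-silyl diene synthesis, without disturbing the triethylsilyl ether.

Step 6
Reactants: 9 methyl (5R)-5,9-dimethyl-5-(triethylsilyloxy)-2-[1-(trimethylsilyloxy)ethylidene]dec-8-enoate
Product: 11 2-[(3R)-3,7-dimethyl-3-(triethylsilyloxy)oct-6-en-1-yl]-1-methoxy-1,3-bis(trimethylsilyloxy)buta-1,3-diene, via lithium dienolate 10 (not isolated)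
Conditions: LDA (1.5 equiv), THF, −78 °C; TMSCl, −78 °C → rt; hexane trituration, filtration under argon, used crude
Reagents that add atoms: chlorotrimethylsilane, C[Si](C)(C)Cl
Why: Kinetic γ-deprotonation of the vinylogous ester by LDA gives the cross-conjugated lithium dienolate, which the hard silyl chloride traps on the ester oxygen to give the 1-methoxy-1,3-bis(silyloxy)diene (the standard preparation of 2-substituted dienes of this class).

Step 7
Reactants: 12 p-coumaric acid
Product: 14 (E)-3-(4-hydroxyphenyl)-N-methoxy-N-methylprop-2-enamide, via 1H-benzotriazol-1-yl (E)-3-(4-hydroxyphenyl)prop-2-enoate 13 (not isolated)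
Conditions: MeNH(OMe)·HCl, EDC·HCl, HOBt, N-methylmorpholine, DMF, 0 °C → rt
Reagents that add atoms: N,O-dimethylhydroxylamine hydrochloride, CNOC.Cl
Why: Carbodiimide/HOBt amide coupling: the active ester is aminolysed by the much more nucleophilic N,O-dimethylhydroxylamine faster than it can acylate the free phenol, and the (E)-alkene is untouched.

Step 8
Reactants: 14 (E)-3-(4-hydroxyphenyl)-N-methoxy-N-methylprop-2-enamide
Product: 15 (E)-3-[4-(tert-butyldimethylsilyloxy)phenyl]-N-methoxy-N-methylprop-2-enamide
Conditions: TBSCl, imidazole, DMF, rt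
Reagents that add atoms: tert-butyldimethylsilyl chloride, CC(C)(C)[Si](C)(C)Cl
Why: Silylation of a phenol with a silyl chloride and imidazole in DMF is routine and masks the acidic OH before the Grignard step.

Step 9
Reactants: 15 (E)-3-[4-(tert-butyldimethylsilyloxy)phenyl]-N-methoxy-N-methylprop-2-enamide; 16 ethynylmagnesium bromide
Product: 18 (E)-1-[4-(tert-butyldimethylsilyloxy)phenyl]pent-1-en-4-yn-3-one, via bromomagnesium hemiaminal alkoxide 17 (not isolated)
Conditions: HC≡CMgBr (0.5 M in THF, 2.5 equiv), THF, 0 °C; inverse quench into cold 1 M HCl/Et2O; used promptly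
Reagents that add atoms: none
Why: Weinreb ketone synthesis: the acetylide adds 1,2 to the amide and the magnesium-chelated tetrahedral adduct 17 persists until the quench, which rules out over-addition, while the inverse acidic quench protonates the liberated N,O-dimethylhydroxylamine before it can add to the terminal ynone.

Step 10
Reactants: 11 2-[(3R)-3,7-dimethyl-3-(triethylsilyloxy)oct-6-en-1-yl]-1-methoxy-1,3-bis(trimethylsilyloxy)buta-1,3-diene; 18 (E)-1-[4-(tert-butyldimethylsilyloxy)phenyl]pent-1-en-4-yn-3-one
Product: 20 (E)-3-[4-(tert-butyldimethylsilyloxy)phenyl]-1-{2,4-dihydroxy-3-[(3R)-3,7-dimethyl-3-(triethylsilyloxy)oct-6-en-1-yl]phenyl}prop-2-en-1-one, via mixed-ketal cyclohexa-1,4-diene cycloadduct 19 (not isolated)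
Conditions: 11 (1.5 equiv), toluene, −20 °C → rt (45 °C if needed); then THF, 10% aq citric acid, 0 °C → rt
Reagents that add atoms: none
Why: The diene reacts as an electron-rich 2-alkyl vinylketene acetal in a normal-demand Diels–Alder reaction (in the asynchronous limit a Mukaiyama–Michael addition followed by closure of the allenolate onto the silyloxycarbenium carbon): its unsubstituted C4 methylene bonds to the terminal alkyne carbon (C5'–C6') and its ketene-acetal carbon to the carbonyl-bearing alkyne carbon (C1'–C2'), giving cyclohexa-1,4-diene 19. Mild aqueous acid then cleaves the two O–SiMe3 bonds, the resulting hemiketal expels methanol and the cyclohexenedione enolises irreversibly to the resorcinol. The closest known reaction type is the cycloaddition–aromatisation of 1-alkoxy-1,3-bis(silyloxy)buta-1,3-dienes and related oxygenated vinylketene acetals with acetylenic ketones and esters, which gives 2,4-dihydroxyaryl carbonyl compounds. The single new ring, the six-membered A ring, is closed by this intermolecular [4+2] annulation, both new bonds forming between the diene termini and the two alkyne carbons. No stereocentre is created that persists (the ketal carbon of 19 is erased on aromatisation) and the remote (R)-carbinol is not involved. The step needs regioselectivity, secured by the match of the largest diene HOMO coefficient at C4 with the β-carbon of the ynone; chemoselectivity for the alkyne over the styryl C=C, secured by the unhindered terminal sp carbon against a β-aryl alkene deactivated by the para-silyloxy donor; and loss of methanol rather than silanol, secured by hydrolysing the Si–O bonds before the ketal can ionise.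

Step 11
Reactants: 20 (E)-3-[4-(tert-butyldimethylsilyloxy)phenyl]-1-{2,4-dihydroxy-3-[(3R)-3,7-dimethyl-3-(triethylsilyloxy)oct-6-en-1-yl]phenyl}prop-2-en-1-one
Product: 21 (E)-1-{2,4-dihydroxy-3-[(3R)-3-hydroxy-3,7-dimethyloct-6-en-1-yl]phenyl}-3-(4-hydroxyphenyl)prop-2-en-1-one
Conditions: TBAF (3 equiv), AcOH (3 equiv), THF, 0 °C → rt
Reagents that add atoms: none
Why: Fluoride-driven desilylation (formation of strong Si–F bonds) removes the aryl and the tertiary silyl ether, and buffering with acetic acid keeps the 2'-phenol protonated so that oxa-Michael closure to the flavanone is avoided, as is any acid-promoted chroman formation from the tertiary carbinol; the stereocentre is not touched.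

## Compound list

1 | (R)-(−)-linalool | CC(C)=CCC[C@@](C)(O)C=C | starting material
2 | 9-[(3S)-3-hydroxy-3,7-dimethyloct-6-en-1-yl]-9-borabicyclo[3.3.1]nonane (same spatial arrangement as 1; the descriptor changes only because boron lowers the CIP rank of that branch) | CC(C)=CCC[C@@](C)(O)CCB1C2CCCC1CCC2 | intermediate
3 | (R)-3,7-dimethyloct-6-ene-1,3-diol | CC(C)=CCC[C@@](C)(O)CCO | intermediate
4 | (R)-1-iodo-3,7-dimethyloct-6-en-3-ol | CC(C)=CCC[C@@](C)(O)CCI | intermediate
5 | triethyl{[(3R)-1-iodo-3,7-dimethyloct-6-en-3-yl]oxy}silane | CC(C)=CCC[C@@](C)(O[Si](CC)(CC)CC)CCI | intermediate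
6 | methyl acetoacetate | CC(=O)CC(=O)OC | starting material
7 | sodium enolate of methyl acetoacetate | [Na+].COC(=O)C=C(C)[O-] | intermediate
8 | methyl (5R)-2-acetyl-5,9-dimethyl-5-(triethylsilyloxy)dec-8-enoate (C2 epimer mixture) | CC(C)=CCC[C@@](C)(O[Si](CC)(CC)CC)CCC(C(C)=O)C(=O)OC | intermediate
9 | methyl (5R)-5,9-dimethyl-5-(triethylsilyloxy)-2-[1-(trimethylsilyloxy)ethylidene]dec-8-enoate (E/Z mixture) | CC(C)=CCC[C@@](C)(O[Si](CC)(CC)CC)CCC(C(=O)OC)=C(C)O[Si](C)(C)C | intermediate
10 | lithium dienolate of 9 (lithium 2-[(3R)-3,7-dimethyl-3-(triethylsilyloxy)oct-6-en-1-yl]-1-methoxy-3-(trimethylsilyloxy)buta-1,3-dien-1-olate) | [Li+].CC(C)=CCC[C@@](C)(O[Si](CC)(CC)CC)CCC(C(=C)O[Si](C)(C)C)=C(OC)[O-] | intermediate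
11 | 2-[(3R)-3,7-dimethyl-3-(triethylsilyloxy)oct-6-en-1-yl]-1-methoxy-1,3-bis(trimethylsilyloxy)buta-1,3-diene | CC(C)=CCC[C@@](C)(O[Si](CC)(CC)CC)CCC(C(=C)O[Si](C)(C)C)=C(OC)O[Si](C)(C)C | intermediate
12 | p-coumaric acid [(E)-3-(4-hydroxyphenyl)prop-2-enoic acid] | O=C(O)/C=C/c1ccc(O)cc1 | starting material
13 | 1H-benzotriazol-1-yl (E)-3-(4-hydroxyphenyl)prop-2-enoate | O=C(/C=C/c1ccc(O)cc1)On1nnc2ccccc12 | intermediate
14 | (E)-3-(4-hydroxyphenyl)-N-methoxy-N-methylprop-2-enamide | CON(C)C(=O)/C=C/c1ccc(O)cc1 | intermediate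
15 | (E)-3-[4-(tert-butyldimethylsilyloxy)phenyl]-N-methoxy-N-methylprop-2-enamide | CON(C)C(=O)/C=C/c1ccc(O[Si](C)(C)C(C)(C)C)cc1 | intermediate
16 | ethynylmagnesium bromide | C#C[Mg]Br | starting material
17 | bromomagnesium (E)-1-[4-(tert-butyldimethylsilyloxy)phenyl]-3-[methoxy(methyl)amino]pent-1-en-4-yn-3-olate | C#CC(O[Mg]Br)(N(C)OC)/C=C/c1ccc(O[Si](C)(C)C(C)(C)C)cc1 | intermediate
18 | (E)-1-[4-(tert-butyldimethylsilyloxy)phenyl]pent-1-en-4-yn-3-one | C#CC(=O)/C=C/c1ccc(O[Si](C)(C)C(C)(C)C)cc1 | intermediate
19 | (E)-3-[4-(tert-butyldimethylsilyloxy)phenyl]-1-{5-[(3R)-3,7-dimethyl-3-(triethylsilyloxy)oct-6-en-1-yl]-6-methoxy-4,6-bis(trimethylsilyloxy)cyclohexa-1,4-dien-1-yl}prop-2-en-1-one (epimers at the ketal carbon) | CC(C)=CCC[C@@](C)(O[Si](CC)(CC)CC)CCC1=C(O[Si](C)(C)C)CC=C(C(=O)/C=C/c2ccc(O[Si](C)(C)C(C)(C)C)cc2)C1(OC)O[Si](C)(C)C | intermediate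
20 | (E)-3-[4-(tert-butyldimethylsilyloxy)phenyl]-1-{2,4-dihydroxy-3-[(3R)-3,7-dimethyl-3-(triethylsilyloxy)oct-6-en-1-yl]phenyl}prop-2-en-1-one | CC(C)=CCC[C@@](C)(O[Si](CC)(CC)CC)CCc1c(O)ccc(C(=O)/C=C/c2ccc(O[Si](C)(C)C(C)(C)C)cc2)c1O | intermediate
21 | (E)-1-{2,4-dihydroxy-3-[(3R)-3-hydroxy-3,7-dimethyloct-6-en-1-yl]phenyl}-3-(4-hydroxyphenyl)prop-2-en-1-one (CNP0156752.1) | CC(C)=CCC[C@@](C)(O)CCc1c(O)ccc(C(=O)/C=C/c2ccc(O)cc2)c1O | target

## Step count and risks

Total step count: 11. Longest linear sequence: 8 steps (steps 1–6, 10, 11, from (R)-linalool); steps 7–9 form the second branch.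

**Risk 1 – step 10.** The diene may add unselectively to the cross-conjugated enynone (at the styryl C=C or the carbonyl), or the terminal enynone may oligomerise faster than it cycloadds; in either case the chalcone-bearing dienophile is lost. The fallback sets out from diene 11 and uses commercial but-3-yn-2-one, a dienophile with a single electrophilic π-bond. The same thermal cycloaddition should give the acetyl-substituted mixed-ketal cyclohexa-1,4-diene F1, and the citric acid work-up should give the acetophenone 1-{2,4-dihydroxy-3-[(3R)-3,7-dimethyl-3-(triethylsilyloxy)oct-6-en-1-yl]phenyl}ethan-1-one F2. Claisen–Schmidt condensation of F2 with 4-hydroxybenzaldehyde (aq KOH, EtOH, rt) should then give the triethylsilyl-protected chalcone (E)-1-{2,4-dihydroxy-3-[(3R)-3,7-dimethyl-3-(triethylsilyloxy)oct-6-en-1-yl]phenyl}-3-(4-hydroxyphenyl)prop-2-en-1-one F3. Partial loss of the silyl ether under the basic conditions would be harmless. The buffered fluoride of step 11 brings the sequence back to the route at target 21.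

**Risk 2 – step 6.** γ-Lithiation may be incomplete or followed by C-silylation, and the trimethylsilyl groups of a diene too heavy to distil may be hydrolysed during isolation, so that the key step receives impure diene. The fallback sets out from keto ester 8 and changes the diene to a sturdier one made without strong base. Soft double enolisation with TBSOTf and Et3N (CH2Cl2, 0 °C → rt) should give 2-[(3R)-3,7-dimethyl-3-(triethylsilyloxy)oct-6-en-1-yl]-1-methoxy-1,3-bis(tert-butyldimethylsilyloxy)buta-1,3-diene F4, which can be purified on triethylamine-deactivated silica. Cycloaddition of F4 with 18 under the thermal conditions of step 10 should give the tert-butyldimethylsilyl analogue of the cycloadduct F5. Treating F5 directly with TBAF/AcOH in THF should unmask the enol ether and the ketal, let methanol leave, aromatise the ring and strip the remaining silyl ethers, so that the sequence returns to the route at target 21.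

**Risk 3 – step 9.** The liberated N,O-dimethylhydroxylamine (or a second acetylide) may add in conjugate fashion to the freshly formed terminal ynone during the quench, and the sensitive enynone may polymerise under basic work-up. The fallback sets out from Weinreb amide 15 and forms the ketone by oxidation under neutral conditions. Reduction with DIBAL-H (THF, −78 °C) should give (E)-3-[4-(tert-butyldimethylsilyloxy)phenyl]prop-2-enal F6. Addition of ethynylmagnesium bromide 16 (THF, −78 → 0 °C) should give racemic (E)-1-[4-(tert-butyldimethylsilyloxy)phenyl]pent-1-en-4-yn-3-ol F7. Oxidation of the doubly activated alcohol with MnO2 (CH2Cl2, rt) returns to the route at enynone 18.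

## Further compounds

F1 | step 10 | 1-{5-[(3R)-3,7-dimethyl-3-(triethylsilyloxy)oct-6-en-1-yl]-6-methoxy-4,6-bis(trimethylsilyloxy)cyclohexa-1,4-dien-1-yl}ethan-1-one | CC(C)=CCC[C@@](C)(O[Si](CC)(CC)CC)CCC1=C(O[Si](C)(C)C)CC=C(C(C)=O)C1(OC)O[Si](C)(C)C
F2 | step 10 | 1-{2,4-dihydroxy-3-[(3R)-3,7-dimethyl-3-(triethylsilyloxy)oct-6-en-1-yl]phenyl}ethan-1-one | CC(C)=CCC[C@@](C)(O[Si](CC)(CC)CC)CCc1c(O)ccc(C(C)=O)c1O
F3 | step 10 | (E)-1-{2,4-dihydroxy-3-[(3R)-3,7-dimethyl-3-(triethylsilyloxy)oct-6-en-1-yl]phenyl}-3-(4-hydroxyphenyl)prop-2-en-1-one | CC(C)=CCC[C@@](C)(O[Si](CC)(CC)CC)CCc1c(O)ccc(C(=O)/C=C/c2ccc(O)cc2)c1O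
F4 | step 6 | 2-[(3R)-3,7-dimethyl-3-(triethylsilyloxy)oct-6-en-1-yl]-1-methoxy-1,3-bis(tert-butyldimethylsilyloxy)buta-1,3-diene | CC(C)=CCC[C@@](C)(O[Si](CC)(CC)CC)CCC(C(=C)O[Si](C)(C)C(C)(C)C)=C(OC)O[Si](C)(C)C(C)(C)C
F5 | step 6 | (E)-3-[4-(tert-butyldimethylsilyloxy)phenyl]-1-{4,6-bis(tert-butyldimethylsilyloxy)-5-[(3R)-3,7-dimethyl-3-(triethylsilyloxy)oct-6-en-1-yl]-6-methoxycyclohexa-1,4-dien-1-yl}prop-2-en-1-one | CC(C)=CCC[C@@](C)(O[Si](CC)(CC)CC)CCC1=C(O[Si](C)(C)C(C)(C)C)CC=C(C(=O)/C=C/c2ccc(O[Si](C)(C)C(C)(C)C)cc2)C1(OC)O[Si](C)(C)C(C)(C)C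
F6 | step 9 | (E)-3-[4-(tert-butyldimethylsilyloxy)phenyl]prop-2-enal | O=C/C=C/c1ccc(O[Si](C)(C)C(C)(C)C)cc1
F7 | step 9 | (E)-1-[4-(tert-butyldimethylsilyloxy)phenyl]pent-1-en-4-yn-3-ol (racemic) | C#CC(O)/C=C/c1ccc(O[Si](C)(C)C(C)(C)C)cc1
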